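(The runs were computed from invented constants, noise included.)

Percent of charge multiplied by the charge came out the same, within the scatter, at the last reading of my earlier flasks. At 12.0 min the spring flask held 2.02 mM of target, the noon flask 1.98 mM and the dawn flask 1.91 mM, while the solid substrate charged rose from 22 mM to 58 mM. That spread is smaller than the 0.290 mM that the scatter puts on a single dawn reading. So I read the target as order zero in the solid charged, and the percent as a concentration divided by the charge.

| flask | solid substrate | partner | remark | time |
|---|---|---|---|---|
| spring | 22 mM | 14 mM | run made earlier |  |
| noon | 38 mM | 14 mM | run made earlier |  |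
| dawn | 58 mM | 14 mM | run made earlier |  |
| amber | 20 mM | 14.0 mM |  | 25 min |
| violet | 40 mM | 14.0 mM |  | 25 min |
| teal | 80 mM | 14.0 mM |  | 25 min |

| spring: time / min | spring: target / % | noon: time / min | noon: target / % | dawn: time / min | dawn: target / % |
|---|---|---|---|---|---|
| 1.00 | 0 | 2.50 | 0.5 | 2.50 | 0.3 |
| 2.00 | 1.6 | 5.00 | 2.1 | 5.00 | 1.9 |
| 4.00 | 4.4 | 8.00 | 4.2 | 8.00 | 2.6 |
| 6.00 | 5.8 | 10.0 | 4.5 | 10.0 | 2.3 |
| 12.0 | 9.2 | 12.0 | 5.2 | 12.0 | 3.3 |

(standard deviation of a reading: 0.5 percentage points)

- solid, in amounts per volume of the solution: solid substrate
- what was read earlier has a scatter of 0.5 percentage points, one standard deviation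
- at the start none of the solid substrate is in solution
- "hardly changes" means that all values lie within two and a half points (for a concentration: within two and a half percent of the largest)

1. amount of target at the end, in percent of the solid substrate charged for amber, violet, teal, in this order
2. how that number moves from the first to the last of them (rises, then falls / rises all the way / falls all the way / hardly changes / falls, then rises)

I read the time scales from the spring flask, whose last percentage is the largest. On the first rung, none of the solid substrate was in solution at the start, and the spring flask read 0 % at 1.00 min. On the second, the target in the spring flask had reached 1.28 mM by 6.00 min. On the third, the equally long stretch to 12.0 min added 0.748 mM in the spring flask, which reads as 0.586 of the stretch before. The last rung runs to 25 min, and here I computed a correction to the large part already read. If each further stretch gives that same ratio of the one before, the next two, which nearly reach 25 min, add 0.696 mM. This gave my target level, the concentration of target common to flasks of different charge, 2.72 mM. Dividing by the charges, I expected 13.6 % for amber, 6.80 % for violet and 3.40 % for teal, with each doubling of the charge leaving half the percent.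

The forecast, a little above my reckoning, gave 14 %, 7 % and 3.5 %, falls all the way, holding that “excess solid is merely a reservoir”. The flasks gave 11.5 %, 5.75 % and 2.87 %: falls all the way.

    solid substrate ⇌ dissolved substrate, rate k1*(cs1 - [dissolved substrate]) while solid is left; crystals form when [dissolved substrate] > cs1 (solubility = 8.50 mM, k = 0.00786 s⁻¹)
    dissolved substrate + partner ⇌ target (K = 97.5 L mol⁻¹, k = 0.0640 L mol⁻¹ s⁻¹)
    target ⇌ isomer of the product (K = 8.30, k = 0.00153 s⁻¹)

The target level read back as 2.30 mM in amber and 2.30 mM in teal, which is 0.420 mM below my reckoning. In amber, taking both directions of each step together, the step from dissolved substrate and partner to target had at 25.0 min a relaxation half-life of 6.79 min and the step from target to its isomer one of 6.74 min, both short against the 25 min of the run, and at 25.0 min target was being made, net, at 0.959 times the net rate at which it was used up.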